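Assumptions: the target has no stereocentre and no stereogenic double bond, so the achiral structure is the compound asked for; methyl orsellinate (1) and O‑benzylvanillin (4) are bought.

**Retrosynthetic overview**
1. Target 17 ⇐ four‑fold O‑debenzylation of diarylmethane 16 ⇐ ionic deoxygenation of diarylmethanol 14.
2. 14 ⇐ two molecules of aryllithium 11 (from aryl iodide 10) + ethyl formate, whose formyl carbon becomes the bridging CH2.
3. 10 ⇐ ipso‑iododecarboxylation of bibenzyl acid 9 ⇐ stilbene acid 8 ⇐ dihydroisocoumarin 7 (lactone opening, then C=C reduction).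
4. Key C–C bond: 7 ⇐ aldol addition/lactonisation of the laterally lithiated o‑toluate 3 (an ester dienolate) to aldehyde 4; 3 ⇐ methyl orsellinate 1 by chelation‑controlled 4‑O‑benzylation and 2‑O‑methylation. The ester carbon fixes the later bridge position (ortho to OMe, para to OH).
5. Rings: all four arenes are bought; the only ring closed is the temporary δ‑lactone of 7 (step 3), opened again in step 4.

**Route**

Step 1
Reactants: 1 methyl 2,4-dihydroxy-6-methylbenzoate (methyl orsellinate)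
Product: 2 methyl 4-(benzyloxy)-2-hydroxy-6-methylbenzoate
Conditions: BnBr (1.05 equiv), K2CO3 (1.2 equiv), acetone, reflux
Reagents that add atoms: benzyl bromide, BrCc1ccccc1
Why: Williamson etherification is selective for the 4‑OH because the 2‑OH is tied up in an intramolecular hydrogen bond to the ester carbonyl.

Step 2
Reactants: 2 methyl 4-(benzyloxy)-2-hydroxy-6-methylbenzoate
Product: 3 methyl 4-(benzyloxy)-2-methoxy-6-methylbenzoate
Conditions: MeI (3 equiv), K2CO3 (3 equiv), DMF, 50 °C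
Reagents that add atoms: iodomethane, CI
Why: Williamson methylation of the remaining chelated phenol under forcing conditions, with no other nucleophilic site present.

Step 3
Reactants: 3 methyl 4-(benzyloxy)-2-methoxy-6-methylbenzoate; 4 4-(benzyloxy)-3-methoxybenzaldehyde
Product: 7 (±)-6-(benzyloxy)-3-[4-(benzyloxy)-3-methoxyphenyl]-8-methoxy-3,4-dihydro-1H-isochromen-1-one, via methyl 4-(benzyloxy)-2-(lithiomethyl)-6-methoxybenzoate 5 (not isolated), via lithium 2-[5-(benzyloxy)-3-methoxy-2-(methoxycarbonyl)phenyl]-1-[4-(benzyloxy)-3-methoxyphenyl]ethan-1-olate 6 (not isolated)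
Conditions: LDA (1.15 equiv), THF, −78 °C, 20 min; then 4 (1.1 equiv), −78 °C → rt; aq. NH4Cl
Reagents that add atoms: none
Why: Lateral lithiation gives the o‑toluate dienolate, which undergoes a vinylogous aldol addition to the non‑enolisable aldehyde, and the alkoxide lactonises with loss of methoxide; the C3 stereocentre forms racemic and is erased in step 4.

Step 4
Reactants: 7 (±)-6-(benzyloxy)-3-[4-(benzyloxy)-3-methoxyphenyl]-8-methoxy-3,4-dihydro-1H-isochromen-1-one
Product: 8 4-(benzyloxy)-2-{(E)-2-[4-(benzyloxy)-3-methoxyphenyl]ethenyl}-6-methoxybenzoic acid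
Conditions: t-BuOK (2.5 equiv), dry DMSO/THF, rt; then cold 1 M HCl to pH 3–4 at 0 °C
Reagents that add atoms: none
Why: E1cB‑type β‑elimination, since C4–H is benzylic and vinylogously α to the lactone carbonyl and the carboxylate is the leaving group, gives the conjugated (E)‑stilbene acid; cold, mild acidification avoids re‑lactonisation.

Step 5
Reactants: 8 4-(benzyloxy)-2-{(E)-2-[4-(benzyloxy)-3-methoxyphenyl]ethenyl}-6-methoxybenzoic acid
Product: 9 4-(benzyloxy)-2-{2-[4-(benzyloxy)-3-methoxyphenyl]ethyl}-6-methoxybenzoic acid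
Conditions: TsNHNH2 (6 equiv, in portions), NaOAc (8 equiv), DME/H2O 1:1, reflux; then 1 M HCl
Reagents that add atoms: none
Why: Diimide reduction transfers H2 to the C=C only, so the two aryl benzyl ethers that Pd/H2 would cleave are kept.

Step 6
Reactants: 9 4-(benzyloxy)-2-{2-[4-(benzyloxy)-3-methoxyphenyl]ethyl}-6-methoxybenzoic acid
Product: 10 5-(benzyloxy)-1-{2-[4-(benzyloxy)-3-methoxyphenyl]ethyl}-2-iodo-3-methoxybenzene
Conditions: I2 (2 equiv), K3PO4 (1 equiv), MeCN, 100 °C, sealed tube, dark; aq. Na2S2O3 wash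
Reagents that add atoms: iodine, II
Why: Transition‑metal‑free ipso‑iododecarboxylation (aromatic Hunsdiecker type) of an electron‑rich, di‑ortho‑substituted benzoate places iodine exactly on the former carboxyl carbon, and I2 without an oxidant does not iodinate the other arene.

Step 7
Reactants: 10 5-(benzyloxy)-1-{2-[4-(benzyloxy)-3-methoxyphenyl]ethyl}-2-iodo-3-methoxybenzene (2.2 equiv relative to ethyl formate)
Product: 14 bis{4-(benzyloxy)-2-{2-[4-(benzyloxy)-3-methoxyphenyl]ethyl}-6-methoxyphenyl}methanol, via {4-(benzyloxy)-2-{2-[4-(benzyloxy)-3-methoxyphenyl]ethyl}-6-methoxyphenyl}lithium 11 (not isolated), via lithium {4-(benzyloxy)-2-{2-[4-(benzyloxy)-3-methoxyphenyl]ethyl}-6-methoxyphenyl}(ethoxy)methanolate 12 (not isolated), via 4-(benzyloxy)-2-{2-[4-(benzyloxy)-3-methoxyphenyl]ethyl}-6-methoxybenzaldehyde 13 (not isolated)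
Conditions: t-BuLi (4.4 equiv, i.e. 2 per ArI), THF, −78 °C, 30 min; HCO2Et (1.0 equiv), −78 → 0 °C, 2 h; aq. NH4Cl
Reagents that add atoms: ethyl formate, CCOC=O
Why: Iodine–lithium exchange with t‑BuLi (the second equivalent destroys t‑BuI, so nothing can alkylate the aryllithium on warming) is followed by double 1,2‑addition of the aryllithium to a formate ester, in which hemiacetal alkoxide 12 collapses to aldehyde 13 and this more electrophilic carbonyl is taken up by a second aryllithium; the carbinol carbon carries two identical aryl groups, so no stereocentre arises.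

Step 8
Reactants: 14 bis{4-(benzyloxy)-2-{2-[4-(benzyloxy)-3-methoxyphenyl]ethyl}-6-methoxyphenyl}methanol
Product: 16 bis{4-(benzyloxy)-2-{2-[4-(benzyloxy)-3-methoxyphenyl]ethyl}-6-methoxyphenyl}methane, via bis{4-(benzyloxy)-2-{2-[4-(benzyloxy)-3-methoxyphenyl]ethyl}-6-methoxyphenyl}methylium trifluoroacetate 15 (not isolated)
Conditions: Et3SiH (5 equiv), TFA (5 equiv), CH2Cl2, −20 → 0 °C, 30 min; aq. NaHCO3
Reagents that add atoms: none
Why: Ionic hydrogenation: the benzhydryl cation, stabilised by four ortho/para alkoxy groups, forms readily and is captured by excess silane faster than it can cyclise onto the tethered arene, while aryl benzyl ethers survive cold TFA.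

Step 9
Reactants: 16 bis{4-(benzyloxy)-2-{2-[4-(benzyloxy)-3-methoxyphenyl]ethyl}-6-methoxyphenyl}methane
Product: 17 4,4'-methylenebis{3-[2-(4-hydroxy-3-methoxyphenyl)ethyl]-5-methoxyphenol} (CNP0079383.0)
Conditions: H2 (1 atm), 10 % Pd/C, EtOAc/MeOH 1:1, rt
Reagents that add atoms: none
Why: Catalytic hydrogenolysis removes the four O‑benzyl groups, while the methyl ethers, the diarylmethane CH2 and the bibenzyl links are inert.

**Compound list**
1 | methyl 2,4-dihydroxy-6-methylbenzoate (methyl orsellinate) | COC(=O)c1c(C)cc(O)cc1O | starting material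
2 | methyl 4-(benzyloxy)-2-hydroxy-6-methylbenzoate | COC(=O)c1c(C)cc(OCc2ccccc2)cc1O | intermediate
3 | methyl 4-(benzyloxy)-2-methoxy-6-methylbenzoate | COC(=O)c1c(C)cc(OCc2ccccc2)cc1OC | intermediate
4 | 4-(benzyloxy)-3-methoxybenzaldehyde (O-benzylvanillin) | O=Cc1ccc(OCc2ccccc2)c(OC)c1 | starting material
5 | methyl 4-(benzyloxy)-2-(lithiomethyl)-6-methoxybenzoate | [Li]Cc1cc(OCc2ccccc2)cc(OC)c1C(=O)OC | intermediate (not isolated)
6 | lithium 2-[5-(benzyloxy)-3-methoxy-2-(methoxycarbonyl)phenyl]-1-[4-(benzyloxy)-3-methoxyphenyl]ethan-1-olate (racemic) | [Li+].[O-]C(Cc1cc(OCc2ccccc2)cc(OC)c1C(=O)OC)c1ccc(OCc2ccccc2)c(OC)c1 | intermediate (not isolated)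
7 | (±)-6-(benzyloxy)-3-[4-(benzyloxy)-3-methoxyphenyl]-8-methoxy-3,4-dihydro-1H-isochromen-1-one (racemic) | O=C1OC(c2ccc(OCc3ccccc3)c(OC)c2)Cc2cc(OCc3ccccc3)cc(OC)c21 | intermediate
8 | 4-(benzyloxy)-2-{(E)-2-[4-(benzyloxy)-3-methoxyphenyl]ethenyl}-6-methoxybenzoic acid | OC(=O)c1c(/C=C/c2ccc(OCc3ccccc3)c(OC)c2)cc(OCc2ccccc2)cc1OC | intermediate
9 | 4-(benzyloxy)-2-{2-[4-(benzyloxy)-3-methoxyphenyl]ethyl}-6-methoxybenzoic acid | OC(=O)c1c(CCc2ccc(OCc3ccccc3)c(OC)c2)cc(OCc2ccccc2)cc1OC | intermediate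
10 | 5-(benzyloxy)-1-{2-[4-(benzyloxy)-3-methoxyphenyl]ethyl}-2-iodo-3-methoxybenzene | Ic1c(CCc2ccc(OCc3ccccc3)c(OC)c2)cc(OCc2ccccc2)cc1OC | intermediate
11 | {4-(benzyloxy)-2-{2-[4-(benzyloxy)-3-methoxyphenyl]ethyl}-6-methoxyphenyl}lithium | [Li]c1c(CCc2ccc(OCc3ccccc3)c(OC)c2)cc(OCc2ccccc2)cc1OC | intermediate (not isolated)
12 | lithium {4-(benzyloxy)-2-{2-[4-(benzyloxy)-3-methoxyphenyl]ethyl}-6-methoxyphenyl}(ethoxy)methanolate | [Li+].[O-]C(OCC)c1c(CCc2ccc(OCc3ccccc3)c(OC)c2)cc(OCc2ccccc2)cc1OC | intermediate (not isolated)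
13 | 4-(benzyloxy)-2-{2-[4-(benzyloxy)-3-methoxyphenyl]ethyl}-6-methoxybenzaldehyde | O=Cc1c(CCc2ccc(OCc3ccccc3)c(OC)c2)cc(OCc2ccccc2)cc1OC | intermediate (not isolated)
14 | bis{4-(benzyloxy)-2-{2-[4-(benzyloxy)-3-methoxyphenyl]ethyl}-6-methoxyphenyl}methanol | OC(c1c(CCc2ccc(OCc3ccccc3)c(OC)c2)cc(OCc2ccccc2)cc1OC)c1c(CCc2ccc(OCc3ccccc3)c(OC)c2)cc(OCc2ccccc2)cc1OC | intermediate
15 | bis{4-(benzyloxy)-2-{2-[4-(benzyloxy)-3-methoxyphenyl]ethyl}-6-methoxyphenyl}methylium trifluoroacetate | [CH+](c1c(CCc2ccc(OCc3ccccc3)c(OC)c2)cc(OCc2ccccc2)cc1OC)c1c(CCc2ccc(OCc3ccccc3)c(OC)c2)cc(OCc2ccccc2)cc1OC.[O-]C(=O)C(F)(F)F | intermediate (not isolated)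
16 | bis{4-(benzyloxy)-2-{2-[4-(benzyloxy)-3-methoxyphenyl]ethyl}-6-methoxyphenyl}methane | C(c1c(CCc2ccc(OCc3ccccc3)c(OC)c2)cc(OCc2ccccc2)cc1OC)c1c(CCc2ccc(OCc3ccccc3)c(OC)c2)cc(OCc2ccccc2)cc1OC | intermediate
17 | 4,4'-methylenebis{3-[2-(4-hydroxy-3-methoxyphenyl)ethyl]-5-methoxyphenol} | COc1cc(CCc2cc(O)cc(OC)c2Cc2c(CCc3ccc(O)c(OC)c3)cc(O)cc2OC)ccc1O | target

**Totals**
Total steps: 9. Longest linear sequence: 9 steps (1 → 17); two molecules of iodide 10 are joined in step 7.

**Three steps most likely to fail, with fallbacks**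

Step 7 (the second addition joins two di‑ortho‑substituted partners and may stop at the aldehyde, or the aryllithium may be quenched before it adds). The fallback sets out from 10 and builds the carbinol in two separate operations with an organomagnesium reagent instead of a one‑pot double addition to a formate. i‑PrMgCl·LiCl (1.1 equiv, THF, 0 °C → rt) converts 10 by iodine–magnesium exchange to the arylmagnesium chloride F1. One portion of this is quenched with DMF to give the chloromagnesium hemiaminal alkoxide F2, and aqueous NH4Cl then releases aldehyde 13, which is now isolated and purified. A second portion of the arylmagnesium chloride F1, made the same way, is added to purified 13 in THF at 0 °C → rt, and the route is rejoined at 14.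

Step 6 (iododecarboxylation; risks are incomplete conversion or further iodination of the electron‑rich ring). The fallback sets out from 9 and replaces decarboxylative halogenation by a Curtius/Sandmeyer sequence. DPPA and Et3N in toluene give the acyl azide F3, which rearranges at 90 °C to the isocyanate F4. Aqueous KOH/THF hydrolyses this to the aniline F5. Diazotisation with p‑TsOH and NaNO2 in MeCN/H2O gives the arenediazonium tosylate F6, which KI converts to the iodide; the route is rejoined at 10.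

Step 3 (the lithiated ester can self‑condense with unreacted 3, or the adduct may not lactonise fully). The fallback sets out from 3 and keeps the same aldol bond construction but uses a carboxylate donor that cannot act as an acylating agent. Saponification with KOH in DMSO/H2O gives 4-(benzyloxy)-2-methoxy-6-methylbenzoic acid F7. LDA (2.2 equiv) at −78 °C gives the dilithio carboxylate/benzylic dianion F8, which adds to aldehyde 4 to give the hydroxy acid F9. Catalytic TsOH in CH2Cl2 cyclodehydrates F9, and the route is rejoined at 7.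

**Further compounds**
F1 | step 7 | {4-(benzyloxy)-2-{2-[4-(benzyloxy)-3-methoxyphenyl]ethyl}-6-methoxyphenyl}magnesium chloride (used as its LiCl complex) | Cl[Mg]c1c(CCc2ccc(OCc3ccccc3)c(OC)c2)cc(OCc2ccccc2)cc1OC
F2 | step 7 | chloromagnesium {4-(benzyloxy)-2-{2-[4-(benzyloxy)-3-methoxyphenyl]ethyl}-6-methoxyphenyl}(dimethylamino)methanolate | Cl[Mg]OC(N(C)C)c1c(CCc2ccc(OCc3ccccc3)c(OC)c2)cc(OCc2ccccc2)cc1OC
F3 | step 6 | 4-(benzyloxy)-2-{2-[4-(benzyloxy)-3-methoxyphenyl]ethyl}-6-methoxybenzoyl azide | [N-]=[N+]=NC(=O)c1c(CCc2ccc(OCc3ccccc3)c(OC)c2)cc(OCc2ccccc2)cc1OC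
F4 | step 6 | 5-(benzyloxy)-1-{2-[4-(benzyloxy)-3-methoxyphenyl]ethyl}-2-isocyanato-3-methoxybenzene | O=C=Nc1c(CCc2ccc(OCc3ccccc3)c(OC)c2)cc(OCc2ccccc2)cc1OC
F5 | step 6 | 4-(benzyloxy)-2-{2-[4-(benzyloxy)-3-methoxyphenyl]ethyl}-6-methoxyaniline | Nc1c(CCc2ccc(OCc3ccccc3)c(OC)c2)cc(OCc2ccccc2)cc1OC
F6 | step 6 | 4-(benzyloxy)-2-{2-[4-(benzyloxy)-3-methoxyphenyl]ethyl}-6-methoxybenzenediazonium 4-methylbenzenesulfonate | N#[N+]c1c(CCc2ccc(OCc3ccccc3)c(OC)c2)cc(OCc2ccccc2)cc1OC.Cc1ccc(cc1)S(=O)(=O)[O-]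
F7 | step 3 | 4-(benzyloxy)-2-methoxy-6-methylbenzoic acid | OC(=O)c1c(C)cc(OCc2ccccc2)cc1OC
F8 | step 3 | lithium 4-(benzyloxy)-2-(lithiomethyl)-6-methoxybenzoate | [Li+].[O-]C(=O)c1c(C[Li])cc(OCc2ccccc2)cc1OC
F9 | step 3 | 4-(benzyloxy)-2-{2-[4-(benzyloxy)-3-methoxyphenyl]-2-hydroxyethyl}-6-methoxybenzoic acid (racemic) | OC(=O)c1c(CC(O)c2ccc(OCc3ccccc3)c(OC)c2)cc(OCc2ccccc2)cc1OC
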